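The readings are simulated for substances that don't exist, noise included.

| flask | E | X | temperature | remark | time |
|---|---|---|---|---|---|
| Sunday's | 0.61 M | 1.5 equiv | 50 °C | run made earlier |  |
| grey | 0.41 M | 0.380 equiv | 10 °C |  | 6.0 h |
| violet | 0.41 M | 0.750 equiv | 50 °C |  | 6.0 h |
| green | 0.41 M | 6.00 equiv | 50 °C |  | 6.0 h |
| amber | 0.41 M | 4.50 equiv | 30 °C |  | 6.0 h |
| blue | 0.41 M | 1.50 equiv | 50 °C |  | 6.0 h |

- Sunday's (time / min: Z / %, G / %): 6.00: 12.3, 0.3; 8.00: 14.9, 1.0; 12.0: 16.7, 2.7; 20.0: 21.9, 2.8; 30.0: 22.4, 4.3; 50.0: 22.5, 3.2; 80.0: 18.8, 4.5

(each reading ± 1 percentage point)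

- in percentages every species weighs as the E in it: one Q counts as two
- what was read earlier has a scatter of 1 percentage point, one standard deviation
- steps under discussion: E + X -> Z; X + Z -> G; X + G -> J; 2 E -> Q
- the earlier runs do not show what temperature does; that part of a forecast is a guess

- the flasks put in order of share of Z in all that became Z or G or J, best first, at 6.0 h (grey / violet / green / amber / blue)
- the share of Z in all that became Z or G or J of the flask you put first, at 6.0 h
- the share of Z in all that became Z or G or J of the flask you put last, at 6.0 h

Slowness is the thing to examine first: how slowly does Z fade in Sunday's flask once it has stopped growing?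

What can be read there? Z stands at 22.5% at 50.0 min and at 18.8% at 80.0 min. That is a drop of 3.7 percentage points against a scatter of 1 point, so this is a rough reading, but still a reading.

Why go to logarithms? A pseudo-first-order fade takes off equal powers of ten in equal times, so I count decades. Sunday's drop is 0.0780 of a decade. Dividing by the interval and by the X charged, 0.915 M, gives 0.171 M⁻¹ h⁻¹, the fade number: decades of Z lost per hour for each molar of X.

How is it used? Multiply it by a flask's charged X and its time to get that flask's decades. If Z is made early, the share of Z is the antilogarithm of minus that. Violet gets 0.315 decades, a share of 48.5%. Blue gets 0.629, a share of 23.5%. Green gets 2.52, a share of 0.304%.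

But charged X is not X present, and temperature was never measured. Where is the weak spot? It is amber. At 50 °C amber would get 1.89 decades. My guess divides the fade number by 4 on cooling to 30 °C, which leaves 0.472 decades, a share of 33.7%, and gives amber fewer decades than blue. Grey at 10 °C takes that division squared, so it gets 0.00996 decades, a share of 97.7%. My order is therefore grey, violet, amber, blue, green.

The forecast has grey > violet > blue > amber > green, with top 97% and low 0.02%, and says of amber's place “though this is a guess”, so it parts from my order on amber and blue.

The flasks stand grey > violet > amber > blue > green, with top 97.9% and low 0%.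

    E + X → Z (k = 2.10 M⁻¹ h⁻¹, Ea = 80.0 kJ mol⁻¹)
    X + Z → G (k = 1.20 M⁻¹ h⁻¹, Ea = 64.0 kJ mol⁻¹)
    X + G → J (k = 6.60 M⁻¹ h⁻¹, Ea = 75.0 kJ mol⁻¹)
    2 E → Q (k = 5.00 M⁻¹ h⁻¹, Ea = 59.0 kJ mol⁻¹)
    (constants at 50 °C)

Amber gives 21.1% and blue 18.7%, and at 6.00 h amber still holds 70% of its X, blue 29%. Read back, amber's share is 0.676 decades against the 1.89 that the fade number gives at 50 °C, a ratio of 2.80 that carries the cooling and the fade number's own error together. The same green flask run at 25 °C stands at 25.2%, which is 0.598 decades against the 2.52 that the fade number gives green at 50 °C, a ratio of 4.21.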